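**Retrosynthetic overview**
- Feature: ring A carries three mutually meta oxygens. O1 (on C8a) and O5 flank C4a, O7 lies para to C4a, and only O7 is galloylated. Ring A is therefore built so that each oxygen is born with its own substituent (OH, OTIPS, O-allyl).
- Late disconnections: the O7–C(=O) ester (Steglich galloylation after deallylation) and O1–C2 (Mitsunobu closure of ring C with inversion, anti carbinol to 2,3-cis).
- Key disconnection: ring A splits into 3-allyloxycyclobutenone (C8a, C6, C7, C8) and a chain-bearing triisopropylsiloxyalkyne (C4a, C5). A cyclobutenone–ynol ether benzannulation forms C4a–C8a, C5–C6 and C8–C8a.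
- The siloxyalkyne comes from 3,4,5-tris(benzyloxy)benzaldehyde by vinyl addition, Sharpless kinetic-resolution epoxidation (sets both stereocentres), acetylide opening of the terminal epoxide (C4–C4a), neutral benzylation and acetylide oxidation/silylation.
- Ring order: ring B and the galloyl ring are bought, ring A forms in step 10, ring C in step 12.

Key step: step 10

Assumption: 3-ethoxycyclobut-2-en-1-one, 3,4,5-trihydroxybenzaldehyde and 3,4,5-tris(benzyloxy)benzoic acid are taken as purchasable; flavan numbering (O1, C2–C4, C4a, C5–C8, C8a) is used for the atoms of the target throughout.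

**Step 1**
Reactants: 1 3,4,5-trihydroxybenzaldehyde
Product: 2 3,4,5-tris(benzyloxy)benzaldehyde
Conditions: BnBr (3.5 equiv), K2CO3, DMF, 60 °C, Ar
Reagents that add atoms: benzyl bromide BrCc1ccccc1
Why: Williamson ether synthesis on three acidic phenols, run under argon so that the pyrogallol unit is not oxidised before it is capped.

**Step 2**
Reactants: 2 3,4,5-tris(benzyloxy)benzaldehyde; 3 vinylmagnesium bromide
Product: 4 rac-1-[3,4,5-tris(benzyloxy)phenyl]prop-2-en-1-ol
Conditions: THF, −78 → 0 °C; aq. NH4Cl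
Reagents that add atoms: none
Why: Grignard 1,2-addition to a non-enolisable aldehyde; the carbinol is made racemic on purpose because the next step resolves it.

**Step 3**
Reactants: 4 rac-1-[3,4,5-tris(benzyloxy)phenyl]prop-2-en-1-ol
Product: 5 (S)-[(2R)-oxiran-2-yl][3,4,5-tris(benzyloxy)phenyl]methanol (erythro epoxy alcohol)
Conditions: Ti(OiPr)4 (0.15 equiv), L-(+)-DIPT (0.2 equiv), t-BuOOH (0.45 equiv), 4 Å MS, CH2Cl2, −20 °C
Reagents that add atoms: tert-butyl hydroperoxide CC(C)(C)OO
Why: Sharpless asymmetric epoxidation run as a kinetic resolution: with the L-(+)-tartrate the (R)-carbinol is the fast-reacting enantiomer and oxygen goes to the face that gives the erythro (anti) epoxy alcohol, so the catalyst fixes the carbinol carbon (future C2, S after the change of CIP priorities) and the oxirane carbon (future C3, R), while the slow (S)-alcohol stays behind and is removed by chromatography.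

**Step 4**
Reactants: 5 (S)-[(2R)-oxiran-2-yl][3,4,5-tris(benzyloxy)phenyl]methanol
Product: 6 triethyl{(S)-[(2R)-oxiran-2-yl][3,4,5-tris(benzyloxy)phenyl]methoxy}silane
Conditions: TESCl, imidazole, CH2Cl2, 0 °C
Reagents that add atoms: chlorotriethylsilane CC[Si](Cl)(CC)CC
Why: Standard imidazole-mediated silylation of the only hydroxyl group, mild enough to avoid Payne rearrangement of the epoxy alcohol.

**Step 5**
Reactants: 6 triethyl{(S)-[(2R)-oxiran-2-yl][3,4,5-tris(benzyloxy)phenyl]methoxy}silane; 7 (trimethylsilyl)acetylene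
Product: 9 (1S,2R)-1-(triethylsilyloxy)-5-(trimethylsilyl)-1-[3,4,5-tris(benzyloxy)phenyl]pent-4-yn-2-ol, via lithium trimethylsilylacetylide 8 (not isolated)
Conditions: 7, n-BuLi, THF, −78 °C; BF3·OEt2; then 6, −78 °C; H2O quench
Reagents that add atoms: none
Why: Yamaguchi-type BF3-assisted opening of a terminal epoxide by a lithium acetylide, an SN2 attack at the unhindered CH2 (forms C4–C4a) that touches neither stereocentre, and the boron-bound alkoxide at −78 °C should not trigger silyl migration.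

**Step 6**
Reactants: 9 (1S,2R)-1-(triethylsilyloxy)-5-(trimethylsilyl)-1-[3,4,5-tris(benzyloxy)phenyl]pent-4-yn-2-ol
Product: 10 [(4R,5S)-4-(benzyloxy)-5-(triethylsilyloxy)-5-[3,4,5-tris(benzyloxy)phenyl]pent-1-yn-1-yl]trimethylsilane
Conditions: 2-benzyloxy-1-methylpyridinium triflate (2 equiv), MgO, PhCF3, 85 °C
Reagents that add atoms: 2-benzyloxy-1-methylpyridinium triflate C[n+]1ccccc1OCc1ccccc1.[O-]S(=O)(=O)C(F)(F)F
Why: Neutral benzyl transfer from the 2-benzyloxypyridinium salt (thermal release of a benzyl cation equivalent, MgO as acid scavenger) etherifies the secondary alcohol without forming an alkoxide, so the neighbouring triethylsilyl group should not migrate from oxygen to oxygen as it would under NaH/BnBr.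

**Step 7**
Reactants: 10 [(4R,5S)-4-(benzyloxy)-5-(triethylsilyloxy)-5-[3,4,5-tris(benzyloxy)phenyl]pent-1-yn-1-yl]trimethylsilane
Product: 11 (4R,5S)-4-(benzyloxy)-5-(triethylsilyloxy)-5-[3,4,5-tris(benzyloxy)phenyl]pent-1-yne
Conditions: K2CO3 (cat.), MeOH–THF, 0 °C → rt
Reagents that add atoms: none
Why: Base-catalysed methanolysis of the C(sp)–Si bond (protiodesilylation), which is much faster than attack on the hindered secondary O–SiEt3 group.

**Step 8**
Reactants: 11 (4R,5S)-4-(benzyloxy)-5-(triethylsilyloxy)-5-[3,4,5-tris(benzyloxy)phenyl]pent-1-yne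
Product: 14 (4R,5S)-4-(benzyloxy)-5-(triethylsilyloxy)-5-[3,4,5-tris(benzyloxy)phenyl]pent-1-yn-1-yl triisopropylsilyl ether, via lithium acetylide 12 (not isolated), via lithium ynolate 13 (not isolated)
Conditions: n-BuLi, THF, −78 °C; LiOOt-Bu (from t-BuOOH and LiN(SiMe3)2, THF, −78 °C), −78 → 0 °C; TIPSOTf, −78 → 0 °C; chromatography on Et3N-deactivated silica
Reagents that add atoms: tert-butyl hydroperoxide CC(C)(C)OO; triisopropylsilyl triflate CC(C)[Si](C(C)C)(C(C)C)OS(=O)(=O)C(F)(F)F
Why: Oxidation of a lithium acetylide by lithium tert-butyl peroxide (the acetylide carbon attacks the O–O bond) gives the lithium ynolate, and the bulky silyl triflate traps it on oxygen rather than carbon to give the siloxyalkyne.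

**Step 9**
Reactants: 15 3-ethoxycyclobut-2-en-1-one
Product: 16 3-(allyloxy)cyclobut-2-en-1-one
Conditions: allyl alcohol (large excess), PPTS (cat.), rt, EtOH stripped under reduced pressure
Reagents that add atoms: allyl alcohol C=CCO
Why: Acid-catalysed alkoxy exchange of a vinylogous ester (conjugate addition of allyl alcohol at C3, then loss of ethanol), driven by the excess of allyl alcohol and removal of the more volatile ethanol.

**Step 10**
Reactants: 14 (4R,5S)-4-(benzyloxy)-5-(triethylsilyloxy)-5-[3,4,5-tris(benzyloxy)phenyl]pent-1-yn-1-yl triisopropylsilyl ether; 16 3-(allyloxy)cyclobut-2-en-1-one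
Product: 21 2-[(2R,3S)-2-(benzyloxy)-3-(triethylsilyloxy)-3-[3,4,5-tris(benzyloxy)phenyl]propyl]-5-(allyloxy)-3-(triisopropylsilyloxy)phenol, via allyloxyvinylketene 17 (not isolated), via alkenylcyclobutenone adduct 18 (not isolated), via dienylketene 19 (not isolated), via cyclohexadienone tautomer 20 (not isolated)
Conditions: toluene (0.5 M), 16 (1.3 equiv, added in portions), 80 °C then 110 °C, sealed tube, Ar
Reagents that add atoms: none
Why: Danheiser benzannulation: heat opens 16 by conrotatory 4π electrocyclic cleavage of C1–C4 to vinylketene 17, the nucleophilic chain-bearing carbon of ynol ether 14 attacks the ketene carbonyl carbon, and [2+2] closure gives the 4-alkenylcyclobutenone 18 (new bonds C4a–C8a and C5–C6). A second, reversible 4π opening turns 18 into dienylketene 19, and ring A closes by thermal disrotatory 6π electrocyclisation (C8–C8a) to dienone 20, which tautomerises irreversibly to phenol 21. The closest known reaction type is the benzannulation of 3-alkyl- and 3-arylcyclobutenones with triisopropylsiloxyalkynes to resorcinol monosilyl ethers; the 3-alkoxy group is only a new substituent, but as part of a vinylogous ester it should retard the first opening, hence the final 110 °C stage and the portionwise addition of 16. No lasting stereocentre is created, since the sp3 ring carbon of 18 is planarised again, and the two side-chain stereocentres take no part in any bond change. The selectivity needed is regiochemical, and it is secured by the polarity match of the ketene (electrophilic at the carbonyl carbon) and the ynol ether (nucleophilic at the carbon β to oxygen), which puts the chain between OH and OTIPS and the allyloxy group para to the chain. Chemoselectivity is secured because 14 has no free OH to trap a ketene and because the temperature stays below that of allyl vinyl ether or allyl aryl ether Claisen rearrangement.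

**Step 11**
Reactants: 21 2-[(2R,3S)-2-(benzyloxy)-3-(triethylsilyloxy)-3-[3,4,5-tris(benzyloxy)phenyl]propyl]-5-(allyloxy)-3-(triisopropylsilyloxy)phenol
Product: 22 2-[(2R,3S)-2-(benzyloxy)-3-hydroxy-3-[3,4,5-tris(benzyloxy)phenyl]propyl]-5-(allyloxy)-3-(triisopropylsilyloxy)phenol
Conditions: AcOH–THF–H2O (3:1:1), rt
Reagents that add atoms: none
Why: Mild acid hydrolysis distinguishes the silyl ethers by size and type: the small alkyl O–SiEt3 group is cleaved, the bulky aryl O–Si(iPr)3 group (labile mainly to base and fluoride) should stay, and the acid is too weak to ionise the benzylic carbinol.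

**Step 12**
Reactants: 22 2-[(2R,3S)-2-(benzyloxy)-3-hydroxy-3-[3,4,5-tris(benzyloxy)phenyl]propyl]-5-(allyloxy)-3-(triisopropylsilyloxy)phenol
Product: 23 (2R,3R)-7-(allyloxy)-3-(benzyloxy)-5-(triisopropylsilyloxy)-2-[3,4,5-tris(benzyloxy)phenyl]chroman
Conditions: PPh3, DIAD, toluene (high dilution), 0 °C → rt
Reagents that add atoms: none
Why: Intramolecular Mitsunobu etherification: the only free phenol (O1) displaces the oxyphosphonium of the only free alcohol in a 6-exo-tet SN2 closure of ring C, so the S carbinol is inverted to 2R and, with 3R untouched, the 2,3-cis chroman should result; the non-polar solvent and low temperature disfavour ionisation of the electron-rich benzylic centre.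

**Step 13**
Reactants: 23 (2R,3R)-7-(allyloxy)-3-(benzyloxy)-5-(triisopropylsilyloxy)-2-[3,4,5-tris(benzyloxy)phenyl]chroman
Product: 24 (2R,3R)-3-(benzyloxy)-5-(triisopropylsilyloxy)-2-[3,4,5-tris(benzyloxy)phenyl]chroman-7-ol
Conditions: Pd(PPh3)4 (cat.), morpholine, THF, rt
Reagents that add atoms: none
Why: Tsuji–Trost-type deallylation: zerovalent palladium ionises the allyl aryl ether to the phenoxide and a π-allyl complex of divalent palladium, and morpholine takes up the allyl group, while benzyl and silyl ethers are inert.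

**Step 14**
Reactants: 24 (2R,3R)-3-(benzyloxy)-5-(triisopropylsilyloxy)-2-[3,4,5-tris(benzyloxy)phenyl]chroman-7-ol; 25 3,4,5-tris(benzyloxy)benzoic acid
Product: 26 (2R,3R)-3-(benzyloxy)-5-(triisopropylsilyloxy)-2-[3,4,5-tris(benzyloxy)phenyl]chroman-7-yl 3,4,5-tris(benzyloxy)benzoate
Conditions: DCC, DMAP (cat.), CH2Cl2, 0 °C → rt
Reagents that add atoms: none
Why: Steglich esterification of the only free hydroxyl group, the unhindered O7 phenol.

**Step 15**
Reactants: 26 (2R,3R)-3-(benzyloxy)-5-(triisopropylsilyloxy)-2-[3,4,5-tris(benzyloxy)phenyl]chroman-7-yl 3,4,5-tris(benzyloxy)benzoate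
Product: 27 (2R,3R)-3-(benzyloxy)-5-hydroxy-2-[3,4,5-tris(benzyloxy)phenyl]chroman-7-yl 3,4,5-tris(benzyloxy)benzoate
Conditions: Bu4NF, AcOH (1:1), THF, 0 °C
Reagents that add atoms: none
Why: Fluoride-induced cleavage of the aryl silyl ether, buffered with acetic acid so that the liberated phenoxide is protonated at once and cannot attack the aryl ester.

**Step 16**
Reactants: 27 (2R,3R)-3-(benzyloxy)-5-hydroxy-2-[3,4,5-tris(benzyloxy)phenyl]chroman-7-yl 3,4,5-tris(benzyloxy)benzoate
Product: 28 (−)-epigallocatechin 7-O-gallate, (2R,3R)-3,5-dihydroxy-2-(3,4,5-trihydroxyphenyl)chroman-7-yl 3,4,5-trihydroxybenzoate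
Conditions: H2 (1 atm), Pd(OH)2/C, THF–EtOAc, rt
Reagents that add atoms: none
Why: Catalytic hydrogenolysis of all seven benzyl ethers under neutral conditions, which should leave the O1–C2 bond of the flavan, the aryl ester and both stereocentres intact.

**Compound list**
1 | 3,4,5-trihydroxybenzaldehyde | O=Cc1cc(O)c(O)c(O)c1 | starting material
2 | 3,4,5-tris(benzyloxy)benzaldehyde | O=Cc1cc(OCc2ccccc2)c(OCc2ccccc2)c(OCc2ccccc2)c1 | intermediate
3 | vinylmagnesium bromide | C=C[Mg]Br | starting material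
4 | rac-1-[3,4,5-tris(benzyloxy)phenyl]prop-2-en-1-ol | OC(C=C)c1cc(OCc2ccccc2)c(OCc2ccccc2)c(OCc2ccccc2)c1 | intermediate
5 | (S)-[(2R)-oxiran-2-yl][3,4,5-tris(benzyloxy)phenyl]methanol | O[C@@H](c1cc(OCc2ccccc2)c(OCc2ccccc2)c(OCc2ccccc2)c1)[C@H]1CO1 | intermediate
6 | triethyl{(S)-[(2R)-oxiran-2-yl][3,4,5-tris(benzyloxy)phenyl]methoxy}silane | CC[Si](CC)(CC)O[C@@H](c1cc(OCc2ccccc2)c(OCc2ccccc2)c(OCc2ccccc2)c1)[C@H]1CO1 | intermediate
7 | (trimethylsilyl)acetylene | C#C[Si](C)(C)C | starting material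
8 | lithium (trimethylsilyl)acetylide | [Li]C#C[Si](C)(C)C | intermediate
9 | (1S,2R)-1-(triethylsilyloxy)-5-(trimethylsilyl)-1-[3,4,5-tris(benzyloxy)phenyl]pent-4-yn-2-ol | CC[Si](CC)(CC)O[C@@H](c1cc(OCc2ccccc2)c(OCc2ccccc2)c(OCc2ccccc2)c1)[C@H](O)CC#C[Si](C)(C)C | intermediate
10 | [(4R,5S)-4-(benzyloxy)-5-(triethylsilyloxy)-5-[3,4,5-tris(benzyloxy)phenyl]pent-1-yn-1-yl]trimethylsilane | CC[Si](CC)(CC)O[C@@H](c1cc(OCc2ccccc2)c(OCc2ccccc2)c(OCc2ccccc2)c1)[C@H](OCc1ccccc1)CC#C[Si](C)(C)C | intermediate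
11 | (4R,5S)-4-(benzyloxy)-5-(triethylsilyloxy)-5-[3,4,5-tris(benzyloxy)phenyl]pent-1-yne | CC[Si](CC)(CC)O[C@@H](c1cc(OCc2ccccc2)c(OCc2ccccc2)c(OCc2ccccc2)c1)[C@H](OCc1ccccc1)CC#C | intermediate
12 | lithium acetylide of 11 | CC[Si](CC)(CC)O[C@@H](c1cc(OCc2ccccc2)c(OCc2ccccc2)c(OCc2ccccc2)c1)[C@H](OCc1ccccc1)CC#C[Li] | intermediate
13 | lithium ynolate from 12 | CC[Si](CC)(CC)O[C@@H](c1cc(OCc2ccccc2)c(OCc2ccccc2)c(OCc2ccccc2)c1)[C@H](OCc1ccccc1)CC#CO[Li] | intermediate
14 | (4R,5S)-4-(benzyloxy)-5-(triethylsilyloxy)-5-[3,4,5-tris(benzyloxy)phenyl]pent-1-yn-1-yl triisopropylsilyl ether | CC[Si](CC)(CC)O[C@@H](c1cc(OCc2ccccc2)c(OCc2ccccc2)c(OCc2ccccc2)c1)[C@H](OCc1ccccc1)CC#CO[Si](C(C)C)(C(C)C)C(C)C | intermediate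
15 | 3-ethoxycyclobut-2-en-1-one | CCOC1=CC(=O)C1 | starting material
16 | 3-(allyloxy)cyclobut-2-en-1-one | C=CCOC1=CC(=O)C1 | intermediate
17 | 3-(allyloxy)buta-1,3-dien-1-one (allyloxyvinylketene) | C=CCOC(=C)C=C=O | intermediate
18 | 4-[1-(allyloxy)vinyl]-3-(triisopropylsilyloxy)cyclobut-2-en-1-one carrying the side chain at C2 (ring C4 unassigned) | CC[Si](CC)(CC)O[C@@H](c1cc(OCc2ccccc2)c(OCc2ccccc2)c(OCc2ccccc2)c1)[C@H](OCc1ccccc1)CC1=C(O[Si](C(C)C)(C(C)C)C(C)C)C(C(=C)OCC=C)C1=O | intermediate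
19 | dienylketene, 5-(allyloxy)-3-(triisopropylsilyloxy)hexa-1,3,5-trien-1-one carrying the side chain at C2 (ketene carbon chain and C5 cis on the central double bond) | CC[Si](CC)(CC)O[C@@H](c1cc(OCc2ccccc2)c(OCc2ccccc2)c(OCc2ccccc2)c1)[C@H](OCc1ccccc1)CC(=C=O)/C(O[Si](C(C)C)(C(C)C)C(C)C)=C\C(=C)OCC=C | intermediate
20 | 5-(allyloxy)-3-(triisopropylsilyloxy)cyclohexa-2,4-dien-1-one carrying the side chain at C2 | CC[Si](CC)(CC)O[C@@H](c1cc(OCc2ccccc2)c(OCc2ccccc2)c(OCc2ccccc2)c1)[C@H](OCc1ccccc1)CC1=C(O[Si](C(C)C)(C(C)C)C(C)C)C=C(OCC=C)CC1=O | intermediate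
21 | 2-[(2R,3S)-2-(benzyloxy)-3-(triethylsilyloxy)-3-[3,4,5-tris(benzyloxy)phenyl]propyl]-5-(allyloxy)-3-(triisopropylsilyloxy)phenol | CC[Si](CC)(CC)O[C@@H](c1cc(OCc2ccccc2)c(OCc2ccccc2)c(OCc2ccccc2)c1)[C@H](OCc1ccccc1)Cc1c(O)cc(OCC=C)cc1O[Si](C(C)C)(C(C)C)C(C)C | intermediate
22 | 2-[(2R,3S)-2-(benzyloxy)-3-hydroxy-3-[3,4,5-tris(benzyloxy)phenyl]propyl]-5-(allyloxy)-3-(triisopropylsilyloxy)phenol | O[C@@H](c1cc(OCc2ccccc2)c(OCc2ccccc2)c(OCc2ccccc2)c1)[C@H](OCc1ccccc1)Cc1c(O)cc(OCC=C)cc1O[Si](C(C)C)(C(C)C)C(C)C | intermediate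
23 | (2R,3R)-7-(allyloxy)-3-(benzyloxy)-5-(triisopropylsilyloxy)-2-[3,4,5-tris(benzyloxy)phenyl]chroman | C=CCOc1cc(O[Si](C(C)C)(C(C)C)C(C)C)c2c(c1)O[C@H](c1cc(OCc3ccccc3)c(OCc3ccccc3)c(OCc3ccccc3)c1)[C@H](OCc1ccccc1)C2 | intermediate
24 | (2R,3R)-3-(benzyloxy)-5-(triisopropylsilyloxy)-2-[3,4,5-tris(benzyloxy)phenyl]chroman-7-ol | Oc1cc(O[Si](C(C)C)(C(C)C)C(C)C)c2c(c1)O[C@H](c1cc(OCc3ccccc3)c(OCc3ccccc3)c(OCc3ccccc3)c1)[C@H](OCc1ccccc1)C2 | intermediate
25 | 3,4,5-tris(benzyloxy)benzoic acid | OC(=O)c1cc(OCc2ccccc2)c(OCc2ccccc2)c(OCc2ccccc2)c1 | starting material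
26 | (2R,3R)-3-(benzyloxy)-5-(triisopropylsilyloxy)-2-[3,4,5-tris(benzyloxy)phenyl]chroman-7-yl 3,4,5-tris(benzyloxy)benzoate | O=C(Oc1cc(O[Si](C(C)C)(C(C)C)C(C)C)c2c(c1)O[C@H](c1cc(OCc3ccccc3)c(OCc3ccccc3)c(OCc3ccccc3)c1)[C@H](OCc1ccccc1)C2)c1cc(OCc2ccccc2)c(OCc2ccccc2)c(OCc2ccccc2)c1 | intermediate
27 | (2R,3R)-3-(benzyloxy)-5-hydroxy-2-[3,4,5-tris(benzyloxy)phenyl]chroman-7-yl 3,4,5-tris(benzyloxy)benzoate | O=C(Oc1cc(O)c2c(c1)O[C@H](c1cc(OCc3ccccc3)c(OCc3ccccc3)c(OCc3ccccc3)c1)[C@H](OCc1ccccc1)C2)c1cc(OCc2ccccc2)c(OCc2ccccc2)c(OCc2ccccc2)c1 | intermediate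
28 | (−)-epigallocatechin 7-O-gallate | O=C(Oc1cc(O)c2c(c1)O[C@H](c1cc(O)c(O)c(O)c1)[C@H](O)C2)c1cc(O)c(O)c(O)c1 | target

**Step count**
Total step count: 16. Longest linear sequence: 15 (steps 1–8 and 10–16); step 9 is a one-step side branch.

**Steps most likely to fail**

1. **Step 10.**
   - What may go wrong: the vinylogous-ester cyclobutenone may open too slowly. At the temperature then needed, the vinylketene would be lost to self-condensation or to acylation of the phenol already formed.
   - Fallback: it sets out from 14 and comes back at 21. It makes the same vinylketene 17 without any strained ring.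
   - Purchasable but-2-ynoic acid takes up allyl alcohol under KOH/allyl alcohol at reflux (conjugate addition of the alkoxide) to give (E)-3-(allyloxy)but-2-enoic acid F1.
   - Oxalyl chloride with catalytic DMF in CH2Cl2 at 0 °C converts F1 into (E)-3-(allyloxy)but-2-enoyl chloride F2.
   - Slow addition of Et3N to F2 and 14 in toluene at room temperature causes 1,4-dehydrochlorination to 17. This is trapped by 14 in the established ketene–siloxyalkyne [2+2] cycloaddition to give 18.
   - After filtration of the ammonium salt, heating at 80–110 °C carries 18 through 19 and 20 to 21.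

2. **Step 12.**
   - What may go wrong: the oxyphosphonium intermediate may ionise at the electron-rich benzylic carbon. That would erode the inversion, favour the more stable 2,3-trans ring, or lead to elimination.
   - Fallback: it sets out from 22 and comes back at 23. It sets C2 by hydride delivery instead of by displacement.
   - MnO2 in CH2Cl2 oxidises the benzylic carbinol to (2R)-3-[4-(allyloxy)-2-hydroxy-6-(triisopropylsilyloxy)phenyl]-2-(benzyloxy)-1-[3,4,5-tris(benzyloxy)phenyl]propan-1-one F3.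
   - F3 should sit in equilibrium with its cyclic hemiketal, (3R)-7-(allyloxy)-3-(benzyloxy)-5-(triisopropylsilyloxy)-2-[3,4,5-tris(benzyloxy)phenyl]chroman-2-ol F4.
   - Et3SiH/BF3·OEt2 in CH2Cl2 at −78 °C (ionic reduction of a hemiketal, as in C-aryl glycoside synthesis) ionises F4 to the 2-aryl-3,4-dihydrochromenylium ion F5.
   - In F5 the C3 benzyloxy group should stand pseudoaxial to escape A1,2 strain with the coplanar aryl group. Hydride should then enter from the opposite face and leave aryl and benzyloxy cis.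

3. **Step 9.**
   - What may go wrong: alcoholysis of the strained ring (C–C cleavage to acetoacetate-type esters) may compete with addition–elimination at C3, or the exchange may stall before completion.
   - Fallback: it sets out from 15 and comes back at 16. It forms the O–CH2 bond of the allyl group instead of the ring C3–O bond.
   - Dilute aqueous HCl in THF at 0 °C hydrolyses the enol ether to cyclobutane-1,3-dione F6, a strongly acidic enol.
   - F6 is O-allylated with allyl alcohol under Mitsunobu conditions (PPh3, DIAD, THF, 0 °C).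

**Further compounds**
F1 | step 10 | (E)-3-(allyloxy)but-2-enoic acid | C=CCO/C(C)=C/C(=O)O
F2 | step 10 | (E)-3-(allyloxy)but-2-enoyl chloride | C=CCO/C(C)=C/C(=O)Cl
F3 | step 12 | (2R)-3-[4-(allyloxy)-2-hydroxy-6-(triisopropylsilyloxy)phenyl]-2-(benzyloxy)-1-[3,4,5-tris(benzyloxy)phenyl]propan-1-one | O=C(c1cc(OCc2ccccc2)c(OCc2ccccc2)c(OCc2ccccc2)c1)[C@H](OCc1ccccc1)Cc1c(O)cc(OCC=C)cc1O[Si](C(C)C)(C(C)C)C(C)C
F4 | step 12 | (3R)-7-(allyloxy)-3-(benzyloxy)-5-(triisopropylsilyloxy)-2-[3,4,5-tris(benzyloxy)phenyl]chroman-2-ol (C2 unassigned) | C=CCOc1cc(O[Si](C(C)C)(C(C)C)C(C)C)c2c(c1)OC(O)(c1cc(OCc3ccccc3)c(OCc3ccccc3)c(OCc3ccccc3)c1)[C@H](OCc1ccccc1)C2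
F5 | step 12 | (3R)-7-(allyloxy)-3-(benzyloxy)-5-(triisopropylsilyloxy)-2-[3,4,5-tris(benzyloxy)phenyl]-3,4-dihydrochromenylium ion | C=CCOc1cc(O[Si](C(C)C)(C(C)C)C(C)C)c2c(c1)[O+]=C(c1cc(OCc3ccccc3)c(OCc3ccccc3)c(OCc3ccccc3)c1)[C@H](OCc1ccccc1)C2
F6 | step 9 | cyclobutane-1,3-dione | O=C1CC(=O)C1
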